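The six-membered enone ring (C1, C2, C3, C4, C10, C11) is disconnected at C10–C11 and C3–C4. This ring is fused to the seven-membered ring at C4–C10, and once C5 is a ketone that bond is the alkene of an enone with C10 as its β-carbon. A Diels–Alder reaction of a 1-methoxy-3-silyloxy diene with a 6-silyloxy-3,7,7-trimethylcyclohepta-2,4-dienone therefore builds the enone ring, the quaternary C10 and the cis ring fusion in one operation, under control of the C7 stereocentre taken from (S)-pantolactone. The cyclobutane bond C5–C11 is closed afterwards by a radical addition–fragmentation, and the anti C7/C9 diester is set by Wacker oxidation and Evans–Tishchenko reduction.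

Key step: step 10

Remark: locants C1–C11 are those of the eleven-carbon chain of the target (C1 ketone, C2=C3 with methyl on C3, C6 with two methyls, C7 tiglate, C9 angelate, C10 with one methyl; further bonds C11–C1, C4–C10, C5–C11). Centres that are destroyed later (lactol carbon of 3, carbinol carbon of 8–10, C3 of 14, C5 of 16–18) are carried as epimer mixtures and left undefined in the SMILES.

**Step 1**
Reactants: 1 (S)-pantolactone
Product: 2 (3S)-3-(tert-butyldimethylsilyloxy)-4,4-dimethyloxolan-2-one
Conditions: TBSCl, imidazole, DMF, 25 °C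
Reagents that add atoms: tert-butyldimethylsilyl chloride, CC(C)(C)[Si](C)(C)Cl
Why: Silyl ether formation at the secondary hydroxyl, which does not touch the stereocentre.

**Step 2**
Reactants: 2 (3S)-3-(tert-butyldimethylsilyloxy)-4,4-dimethyloxolan-2-one
Product: 3 (3S)-3-(tert-butyldimethylsilyloxy)-4,4-dimethyloxolan-2-ol (lactol, both anomers)
Conditions: iBu2AlH, CH2Cl2, −78 °C
Reagents that add atoms: none
Why: Partial reduction of a lactone to the lactol, which stops at this stage at low temperature.

**Step 3**
Reactants: 3 (3S)-3-(tert-butyldimethylsilyloxy)-4,4-dimethyloxolan-2-ol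
Product: 4 (3R)-3-(tert-butyldimethylsilyloxy)-2,2-dimethylpent-4-en-1-ol
Conditions: Ph3PCH3Br, KOtBu, THF, 0 °C; then 3, −20 to 0 °C; cold aq. NH4Cl
Reagents that add atoms: methyltriphenylphosphonium bromide, C[P+](c1ccccc1)(c1ccccc1)c1ccccc1.[Br-]
Why: Wittig methylenation of the open hydroxy-aldehyde form of the lactol; the cold quench is meant to keep the silyl group from migrating to the new primary alkoxide, and the stereocentre is unchanged (the descriptor becomes R only through a change of priorities).

**Step 4**
Reactants: 4 (3R)-3-(tert-butyldimethylsilyloxy)-2,2-dimethylpent-4-en-1-ol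
Product: 5 (3R)-3-(tert-butyldimethylsilyloxy)-2,2-dimethylpent-4-enoic acid
Conditions: TEMPO (cat.), PhI(OAc)2, MeCN/H2O, 25 °C
Reagents that add atoms: water, O
Why: Nitroxyl-catalysed oxidation of a primary alcohol to the carboxylic acid, which spares the alkene and the silyl ether and meets no α-hydrogen.

**Step 5**
Reactants: 5 (3R)-3-(tert-butyldimethylsilyloxy)-2,2-dimethylpent-4-enoic acid
Product: 6 (4R)-4-(tert-butyldimethylsilyloxy)-3,3-dimethylhex-5-en-2-one
Conditions: MeLi (2.5 equiv), Et2O, 0 to 25 °C; then aq. NH4Cl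
Reagents that add atoms: methyllithium, [Li]C
Why: Methyl ketone synthesis from a carboxylic acid and methyllithium, in which the tetrahedral adduct survives until work-up so that double addition is avoided; an α-quaternary acid is well suited.

**Step 6**
Reactants: 6 (4R)-4-(tert-butyldimethylsilyloxy)-3,3-dimethylhex-5-en-2-one; 7 but-3-en-2-one (methyl vinyl ketone)
Product: 8 (3R)-3-(tert-butyldimethylsilyloxy)-7-hydroxy-4,4,7-trimethylnona-1,8-dien-5-one (both C7 epimers)
Conditions: LiN(iPr)2, THF, −78 °C; 7, −78 °C; AcOH, −78 °C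
Reagents that add atoms: none
Why: Kinetic aldol (1,2-) addition of the only possible enolate of 6 to the carbonyl of 7, quenched cold before equilibration to the conjugate adduct; the new carbinol centre is formed without control and disappears in step 8.

**Step 7**
Reactants: 8 (3R)-3-(tert-butyldimethylsilyloxy)-7-hydroxy-4,4,7-trimethylnona-1,8-dien-5-one
Product: 9 (6R)-6-(tert-butyldimethylsilyloxy)-3-hydroxy-3,7,7-trimethylcyclohept-4-en-1-one (both C3 epimers)
Conditions: second-generation Grubbs catalyst (5 mol%), CH2Cl2 (5 mM), 40 °C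
Reagents that add atoms: none
Why: Ring-closing metathesis of two monosubstituted alkenes closes the seven-membered ring as the necessarily cis C8=C9 alkene with loss of ethene.

**Step 8**
Reactants: 9 (6R)-6-(tert-butyldimethylsilyloxy)-3-hydroxy-3,7,7-trimethylcyclohept-4-en-1-one
Product: 11 (6R)-6-(tert-butyldimethylsilyloxy)-3,7,7-trimethylcyclohepta-2,4-dien-1-one, via tertiary mesylate 10 (not isolated)
Conditions: MsCl, Et3N, DMAP (cat.), CH2Cl2, 0 to 25 °C
Reagents that add atoms: none
Why: E1cB elimination of the activated tertiary aldol hydroxyl through the only acidic position (C4) gives the conjugated dienone; the quaternary C6 blocks enolisation toward C7, so the stereocentre is safe.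

**Step 9**
Reactants: 12 (E)-4-methoxypent-3-en-2-one
Product: 13 (E)-4-methoxy-2-(trimethylsilyloxy)penta-1,3-diene
Conditions: LiN(iPr)2, THF, −78 °C; TMSCl
Reagents that add atoms: chlorotrimethylsilane, C[Si](C)(C)Cl
Why: Kinetic deprotonation of the acetyl methyl group of the vinylogous ester and O-silylation (silyl enol ether formation) give the diene with the E geometry retained.

**Step 10**
Reactants: 11 (6R)-6-(tert-butyldimethylsilyloxy)-3,7,7-trimethylcyclohepta-2,4-dien-1-one; 13 (E)-4-methoxy-2-(trimethylsilyloxy)penta-1,3-diene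
Product: 15 (4R,7R,10R) cis-fused bicyclic enedione (C1 ketone with C2=C3 and 3-methyl, C5 ketone, C8=C9, 7-OTBS, 6,6-dimethyl, 10-methyl), via silyl enol ether cycloadduct 14 (not isolated)
Conditions: 13 (3 equiv), CH2Cl2, 13 kbar, 30 °C; then 0.1 M HCl, THF, 0 °C
Reagents that add atoms: none
Why: Normal-demand Diels–Alder reaction, concerted but strongly asynchronous: the CH2 terminus of 13 (C11), the most nucleophilic diene carbon, bonds first to the enone β-carbon C10, and the methoxy-bearing terminus (C3) then closes onto C4. The closest known reaction type is the cycloaddition of 1-methoxy-3-silyloxy dienes to cycloalkenones followed by acid-induced loss of methanol, and high pressure is the established remedy for a β,β-disubstituted dienophile. The six-membered ring (C1, C2, C3, C4, C10, C11) closes by suprafacial [4+2] addition across C4=C10, which fixes the cis ring fusion. C10 and C4 are set together: their relative configuration by the suprafacial addition, their absolute configuration by approach of the diene to the face opposite the C7 silyloxy group, whose own face is further shielded by the C6 methyl syn to it. Regiochemistry follows the donor–acceptor match, and C4=C10 reacts in preference to C8=C9 because only it is conjugated directly to the C5 carbonyl. Dilute acid at 0 °C converts 14 into the C2=C3 enone quickly, so that the doubly activated C4–H has little time to epimerise.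

**Step 11**
Reactants: 15 (4R,7R,10R) cis-fused bicyclic enedione
Product: 16 (4R,7R,10R) C5 alcohol of the bicyclic enone (both C5 epimers)
Conditions: NaBH4, MeOH/CH2Cl2 (1:1), −78 °C
Reagents that add atoms: none
Why: Low-temperature borohydride reduction takes a saturated ketone in preference to a conjugated enone and at once removes the acidity of C4–H; the C5 carbinol may form as either epimer because C5 becomes a planar radical in step 14.

**Step 12**
Reactants: 16 (4R,7R,10R) C5 alcohol of the bicyclic enone
Product: 17 (4R,7R,10R) C11=C1 enol triflate (2-triflyloxy-1,3-diene C11=C1–C2=C3) with free C5 hydroxyl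
Conditions: KN(SiMe3)2 (2.2 equiv), THF, −78 °C; PhNTf2, −78 to −40 °C
Reagents that add atoms: N-phenylbis(trifluoromethanesulfonimide), O=S(=O)(N(c1ccccc1)S(=O)(=O)C(F)(F)F)C(F)(F)F
Why: Once the hydroxyl is deprotonated, the second equivalent of base removes the kinetic α′ proton at C11 (kinetic enolate formation of a cyclohexenone), and O-sulfonylation of that enolate gives the enol triflate.

**Step 13**
Reactants: 17 (4R,7R,10R) C11=C1 enol triflate with free C5 hydroxyl
Product: 18 (4R,7R,10R) enol triflate bearing a C5 O-(imidazol-1-ylthiocarbonyl) group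
Conditions: 1,1′-thiocarbonyldiimidazole, DMAP (cat.), ClCH2CH2Cl, 70 °C
Reagents that add atoms: 1,1'-thiocarbonyldiimidazole, S=C(n1ccnc1)n1ccnc1
Why: Thioacylation of the hindered secondary alcohol under neutral conditions installs the radical leaving group of a Barton–McCombie deoxygenation without touching the enol triflate.

**Step 14**
Reactants: 18 (4R,7R,10R) enol triflate bearing a C5 O-(imidazol-1-ylthiocarbonyl) group
Product: 19 (4R,5S,7R,10R,11R) tricyclic enone (cyclobutane C4–C5–C11–C10, C1 ketone with C2=C3, C8=C9, 7-OTBS)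
Conditions: (Me3Si)3SiH, AIBN, PhCF3 (5 mM), 90 °C, slow addition
Reagents that add atoms: none
Why: Proposed new method: the silyl radical cleaves the thiocarbonyl ester to a secondary C5 radical (Barton–McCombie initiation), which adds 4-exo-trig to C11 of the enol triflate; the resulting α-triflyloxy allyl radical fragments irreversibly at O–S to restore the C1 enone and expel SO2 and CF3• (which takes hydrogen from the silane and carries the chain). Carbonyl formation thus pays for the strain of the bicyclo[3.1.1]heptenone, which a reversible aldol closure onto a C5 ketone could not, and no backside attack at the neopentyl C5 is required. C5 and C11 can only adopt the target configuration because C5 must bridge C4 and C11 on the face fixed by the cis fusion. The closest known reaction types are radical addition–fragmentation of enol triflates to α-substituted ketones and 4-exo-trig radical cyclisations that end in a stabilised radical.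

**Step 15**
Reactants: 19 (4R,5S,7R,10R,11R) tricyclic enone
Product: 20 (4R,5S,7R,10R,11R) tricyclic C9 ketone (C1 enone, 7-OTBS)
Conditions: PdCl2 (0.2 equiv), CuCl (0.5 equiv), O2 (1 atm), DMF/H2O (7:1), 40 °C
Reagents that add atoms: water, O
Why: Wacker oxidation of the cis-disubstituted C8=C9 alkene, in which the allylic C7 silyloxy group directs water to the distal carbon C9 and the electron-poor C2=C3 alkene stays inert.

**Step 16**
Reactants: 20 (4R,5S,7R,10R,11R) tricyclic C9 ketone
Product: 21 (4R,5S,7R,10R,11R) C7-hydroxy C9-ketone (C1 enone)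
Conditions: HF·pyridine, THF/pyridine, 0 to 25 °C
Reagents that add atoms: none
Why: Buffered fluoride desilylation frees the C7 hydroxyl without β-elimination or retro-aldol cleavage of the β-hydroxy ketone.

**Step 17**
Reactants: 21 (4R,5S,7R,10R,11R) C7-hydroxy C9-ketone; 22 tiglaldehyde ((E)-2-methylbut-2-enal)
Product: 23 (4R,5S,7R,9R,10R,11R) C7 tiglate with free C9 hydroxyl
Conditions: SmI2 (0.3 equiv), 22 (6 equiv), THF, −10 °C
Reagents that add atoms: none
Why: Evans–Tishchenko reduction, in which the hemiacetal formed on O7 from tiglaldehyde delivers its hydride intramolecularly to the C9 ketone on the face syn to C7–O; this sets C9 anti to C7 and leaves the tiglate on O7 and a free hydroxyl on C9.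

**Step 18**
Reactants: 23 (4R,5S,7R,9R,10R,11R) C7 tiglate with free C9 hydroxyl; 24 angelic acid ((Z)-2-methylbut-2-enoic acid)
Product: 26 target (4R,5S,7R,9R,10R,11R) C7 tiglate C9 angelate, via mixed anhydride 25 (not isolated)
Conditions: 24, 2,4,6-Cl3C6H2COCl, Et3N, toluene, 25 °C; then 23, 80 °C
Reagents that add atoms: none
Why: Yamaguchi esterification through the mixed anhydride acylates the hindered C9 hydroxyl at the angeloyl carbonyl and avoids the Z to E isomerisation that other activations of angelic acid cause.

**Compound list**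

1 | (S)-pantolactone | CC1(C)COC(=O)[C@H]1O | starting material
2 | (3S)-3-(tert-butyldimethylsilyloxy)-4,4-dimethyloxolan-2-one | CC1(C)COC(=O)[C@H]1O[Si](C)(C)C(C)(C)C | intermediate
3 | (3S)-3-(tert-butyldimethylsilyloxy)-4,4-dimethyloxolan-2-ol | CC1(C)COC(O)[C@H]1O[Si](C)(C)C(C)(C)C | intermediate
4 | (3R)-3-(tert-butyldimethylsilyloxy)-2,2-dimethylpent-4-en-1-ol | C=C[C@@H](O[Si](C)(C)C(C)(C)C)C(C)(C)CO | intermediate
5 | (3R)-3-(tert-butyldimethylsilyloxy)-2,2-dimethylpent-4-enoic acid | C=C[C@@H](O[Si](C)(C)C(C)(C)C)C(C)(C)C(=O)O | intermediate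
6 | (4R)-4-(tert-butyldimethylsilyloxy)-3,3-dimethylhex-5-en-2-one | C=C[C@@H](O[Si](C)(C)C(C)(C)C)C(C)(C)C(C)=O | intermediate
7 | but-3-en-2-one | C=CC(C)=O | starting material
8 | (3R)-3-(tert-butyldimethylsilyloxy)-7-hydroxy-4,4,7-trimethylnona-1,8-dien-5-one | C=C[C@@H](O[Si](C)(C)C(C)(C)C)C(C)(C)C(=O)CC(C)(O)C=C | intermediate
9 | (6R)-6-(tert-butyldimethylsilyloxy)-3-hydroxy-3,7,7-trimethylcyclohept-4-en-1-one | O=C1CC(C)(O)C=C[C@@H](O[Si](C)(C)C(C)(C)C)C1(C)C | intermediate
10 | tertiary methanesulfonate of 9 | O=C1CC(C)(OS(C)(=O)=O)C=C[C@@H](O[Si](C)(C)C(C)(C)C)C1(C)C | intermediate (not isolated)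
11 | (6R)-6-(tert-butyldimethylsilyloxy)-3,7,7-trimethylcyclohepta-2,4-dien-1-one | CC1=CC(=O)C(C)(C)[C@H](O[Si](C)(C)C(C)(C)C)C=C1 | intermediate
12 | (E)-4-methoxypent-3-en-2-one | CO/C(C)=C/C(C)=O | starting material
13 | (E)-4-methoxy-2-(trimethylsilyloxy)penta-1,3-diene | CO/C(C)=C/C(=C)O[Si](C)(C)C | intermediate
14 | cis-fused cycloadduct: C1 trimethylsilyl enol ether (C1=C2), 3-methoxy-3-methyl, C5 ketone, ring fusion as in 15 | COC1(C)C=C(O[Si](C)(C)C)C[C@]2(C)C=C[C@@H](O[Si](C)(C)C(C)(C)C)C(C)(C)C(=O)[C@H]12 | intermediate (not isolated)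
15 | (4R,7R,10R) cis-fused bicyclic enedione, 7-OTBS, C8=C9 | CC1=CC(=O)C[C@]2(C)C=C[C@@H](O[Si](C)(C)C(C)(C)C)C(C)(C)C(=O)[C@H]12 | intermediate
16 | (4R,7R,10R) C5 alcohol of 15 | CC1=CC(=O)C[C@]2(C)C=C[C@@H](O[Si](C)(C)C(C)(C)C)C(C)(C)C(O)[C@H]12 | intermediate
17 | (4R,7R,10R) C11=C1 enol triflate, C5 hydroxyl | CC1=CC(OS(=O)(=O)C(F)(F)F)=C[C@]2(C)C=C[C@@H](O[Si](C)(C)C(C)(C)C)C(C)(C)C(O)[C@H]12 | intermediate
18 | (4R,7R,10R) enol triflate, C5 O-(imidazol-1-ylthiocarbonyl) | CC1=CC(OS(=O)(=O)C(F)(F)F)=C[C@]2(C)C=C[C@@H](O[Si](C)(C)C(C)(C)C)C(C)(C)C(OC(=S)n3ccnc3)[C@H]12 | intermediate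
19 | (4R,5S,7R,10R,11R) tricyclic enone, C8=C9, 7-OTBS | C1=C[C@@H](O[Si](C)(C)C(C)(C)C)C(C)(C)[C@@H]2[C@H]3C(=O)C=C(C)[C@@H]2[C@]31C | intermediate
20 | (4R,5S,7R,10R,11R) tricyclic C9 ketone, 7-OTBS | O=C1C[C@@H](O[Si](C)(C)C(C)(C)C)C(C)(C)[C@@H]2[C@H]3C(=O)C=C(C)[C@@H]2[C@]31C | intermediate
21 | (4R,5S,7R,10R,11R) C7-hydroxy C9-ketone | O=C1C[C@@H](O)C(C)(C)[C@@H]2[C@H]3C(=O)C=C(C)[C@@H]2[C@]31C | intermediate
22 | tiglaldehyde | C/C=C(\C)C=O | starting material
23 | (4R,5S,7R,9R,10R,11R) C7 tiglate, C9 hydroxyl | O[C@@H]1C[C@@H](OC(=O)/C(C)=C/C)C(C)(C)[C@@H]2[C@H]3C(=O)C=C(C)[C@@H]2[C@]31C | intermediate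
24 | angelic acid | C/C=C(/C)C(=O)O | starting material
25 | angelic 2,4,6-trichlorobenzoic anhydride | C/C=C(/C)C(=O)OC(=O)c1c(Cl)cc(Cl)cc1Cl | intermediate (not isolated)
26 | target CNP0236543.2, (4R,5S,7R,9R,10R,11R) C7 tiglate C9 angelate | C/C=C(/C)C(=O)O[C@@H]1C[C@@H](OC(=O)/C(C)=C/C)C(C)(C)[C@@H]2[C@H]3C(=O)C=C(C)[C@@H]2[C@]31C | target

**Step count and risks**

Total: 18 steps. Longest linear sequence: 17 steps (steps 1–8 and 10–18; step 9 is a one-step side branch).

Steps most likely to fail:

1. Step 14 (proposed new method). The 4-exo-trig closure may be slower than hydrogen transfer from the silane to the C5 radical, which would end in simple deoxygenation; the closure may also revert before fragmentation, or CF3• may add to the diene of unreacted 18. The fallback is the two-electron closure that is classical for bicyclo[3.1.1]heptan-2-ones. It sets out from 16, using the C5 epimer whose hydroxyl is cis to C4–H (separated by chromatography). MsCl and Et3N in CH2Cl2 at 0 °C give the methanesulfonate F1. KN(SiMe3)2 in THF/DMPU (−78 to 25 °C) then forms the kinetic C11 enolate, which displaces the sulfonate with inversion in an intramolecular 4-exo-tet alkylation. This fallback is itself demanding, because C5 is flanked by the quaternary C6. It returns to the route at 19.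

2. Step 10. The β,β-disubstituted dienophile may react more slowly than the diene decomposes, the facial bias from the remote C7 centre may be incomplete, and C4 may epimerise during unmasking. The fallback replaces the cycloaddition by a stepwise ionic annulation that forms the same two bonds. It sets out from 11 and 13: Me3SiOTf (cat.) in CH2Cl2 at −78 °C promotes a Mukaiyama–Michael addition of C11 to C10 and gives the open-chain adduct F2 (C4=C5 trimethylsilyl enol ether, vinylogous ester side chain on C10). Bu4NF (1 equiv) in THF at −40 °C then releases the C4 enolate, which closes onto C3 by intramolecular conjugate addition and expels methoxide. It returns at 15.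

3. Step 15. Hydroxypalladation may be slow at the hindered alkene or place oxygen at C8 instead of C9. The fallback avoids both the Wacker and the Evans–Tishchenko steps and sets out from 19.
   - mCPBA with NaHCO3 in CH2Cl2 at 0 °C should attack the alkene face opposite the C7 silyloxy group and give the epoxide F3.
   - LiEt3BH in THF opens F3 at the less hindered C8 and also reduces the C1 carbonyl, giving the diol F4.
   - MnO2 in CH2Cl2 reoxidises only the allylic C1 alcohol to the hydroxy enone F5, whose C9 hydroxyl is anti to O7.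
   - Yamaguchi esterification with 24 (through 25) gives the angelate silyl ether F6.
   - HF·pyridine gives the hydroxy angelate F7.
   - Tigloyl chloride, pyridine and DMAP acylate C7. The fallback returns at 26.

**Further compounds**

F1 | step 14 | (4R,5S,7R,10R) C5 methanesulfonate of the bicyclic enone | CC1=CC(=O)C[C@]2(C)C=C[C@@H](O[Si](C)(C)C(C)(C)C)C(C)(C)[C@@H](OS(C)(=O)=O)[C@H]12
F2 | step 10 | Mukaiyama–Michael adduct (C4=C5 trimethylsilyl enol ether, C10 side chain CH2C(=O)CH=C(OMe)CH3) | CO/C(C)=C/C(=O)C[C@]1(C)C=C[C@@H](O[Si](C)(C)C(C)(C)C)C(C)(C)C(O[Si](C)(C)C)=C1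
F3 | step 15 | tricyclic C8–C9 epoxide, oxygen anti to 7-OTBS | O4[C@@H]1[C@H]4[C@@H](O[Si](C)(C)C(C)(C)C)C(C)(C)[C@@H]2[C@H]3C(=O)C=C(C)[C@@H]2[C@]31C
F4 | step 15 | tricyclic C1,C9-diol, 7-OTBS (C1 epimers) | O[C@@H]1C[C@@H](O[Si](C)(C)C(C)(C)C)C(C)(C)[C@@H]2[C@H]3C(O)C=C(C)[C@@H]2[C@]31C
F5 | step 15 | tricyclic C9-hydroxy enone, 7-OTBS | O[C@@H]1C[C@@H](O[Si](C)(C)C(C)(C)C)C(C)(C)[C@@H]2[C@H]3C(=O)C=C(C)[C@@H]2[C@]31C
F6 | step 15 | C9 angelate, 7-OTBS | C/C=C(/C)C(=O)O[C@@H]1C[C@@H](O[Si](C)(C)C(C)(C)C)C(C)(C)[C@@H]2[C@H]3C(=O)C=C(C)[C@@H]2[C@]31C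
F7 | step 15 | C9 angelate, C7 hydroxyl | C/C=C(/C)C(=O)O[C@@H]1C[C@@H](O)C(C)(C)[C@@H]2[C@H]3C(=O)C=C(C)[C@@H]2[C@]31C
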